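**Retrosynthetic overview**
1. Target 20 ⇐ hexa-O-benzyl ether 19 (hydrogenolysis); 19 ⇐ (Z)-allylic alcohol 16 by closing the pyran ring of the 3,4-trans unit through its O1'–C2' bond.
2. Enabling feature: in that ring C4' is a carbinol held between the A' ring (C4a', with the phenol oxygen on C8a') and C3'–C2', and C2' is benzylic to the 4-oxygenated B' ring. A (Z)-C2'=C3' alkene therefore takes oxygen at C3' syn to the C4'–OH (A1,3 strain) and the C8a' phenoxide at C2' with inversion, which is exactly the 2,3-cis-3,4-trans triad.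
3. 16 ⇐ Suzuki–Miyaura union (C6–C6') of bromide 13, which already carries the finished all-cis pyran ring, with boronate 14.
4. 13 ⇐ the same epoxidation/cyclisation on monomer 8, then C4 inversion through ketone 12; 8 and 14 ⇐ one propargylic alcohol 7 ⇐ aldehyde 4 + alkyne 6 (catalytic asymmetric alkynylation).
5. Ring order: the four benzene rings are bought; pyran ring of the all-cis unit (step 7); pyran ring of the 3,4-trans unit last (step 13).

Key step: step 13

Remark: flavan numbering is used; unprimed locants belong to the all-cis (2R,3R,4R) unit, primed locants to the 2,3-cis-3,4-trans (2'R,3'R,4'S) unit, and the units are joined C6–C6'.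

**Route**

Step 1
Reactants: 1 2,3,4-trihydroxybenzaldehyde
Product: 2 3,4-bis(benzyloxy)-2-hydroxybenzaldehyde
Conditions: BnBr (2.1 equiv), K2CO3 (2.2 equiv), DMF, 0 °C to rt
Reagents that add atoms: benzyl bromide, BrCc1ccccc1
Why: Williamson etherification; the 2-OH is tied up in a hydrogen bond/chelate with the aldehyde and is the least nucleophilic phenol, so two equivalents of halide should stop at the 3,4-dibenzyl ether, as is usual for 2,3,4-trihydroxyaryl carbonyl compounds.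

Step 2
Reactants: 2 3,4-bis(benzyloxy)-2-hydroxybenzaldehyde
Product: 3 3,4-bis(benzyloxy)-5-bromo-2-hydroxybenzaldehyde
Conditions: NBS (1.05 equiv), MeCN, 0 °C to rt
Reagents that add atoms: N-bromosuccinimide, O=C1CCC(=O)N1Br
Why: Electrophilic aromatic bromination; C5 is para to the free phenol, ortho to the 4-benzyloxy group and meta to the aldehyde, whereas the only other free position (C6) is meta to the phenol, so the future C6 handle should be placed unambiguously.

Step 3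
Reactants: 3 3,4-bis(benzyloxy)-5-bromo-2-hydroxybenzaldehyde
Product: 4 3,4-bis(benzyloxy)-5-bromo-2-(triisopropylsilyloxy)benzaldehyde
Conditions: TIPSOTf (1.3 equiv), 2,6-lutidine, CH2Cl2, 0 °C to rt
Reagents that add atoms: triisopropylsilyl triflate, CC(C)[Si](OS(=O)(=O)C(F)(F)F)(C(C)C)C(C)C
Why: Silylation of the hindered phenol with the reactive triflate; the bulky aryl silyl ether should survive organozinc reagents, mild aqueous base, Lindlar reduction and peracid, and is the fluoride-labile trigger for ring closure.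

Step 4
Reactants: 5 4-(benzyloxy)benzaldehyde
Product: 6 1-(benzyloxy)-4-ethynylbenzene
Conditions: dimethyl (1-diazo-2-oxopropyl)phosphonate (1.2 equiv), K2CO3, MeOH, rt
Reagents that add atoms: dimethyl (1-diazo-2-oxopropyl)phosphonate, COP(=O)(OC)C(=[N+]=[N-])C(C)=O
Why: Ohira–Bestmann variant of the Seyferth–Gilbert homologation, which converts aryl aldehydes into terminal alkynes under mild base without touching the benzyl ether.

Step 5
Reactants: 4 3,4-bis(benzyloxy)-5-bromo-2-(triisopropylsilyloxy)benzaldehyde; 6 1-(benzyloxy)-4-ethynylbenzene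
Product: 7 (R)-1-[3,4-bis(benzyloxy)-5-bromo-2-(triisopropylsilyloxy)phenyl]-3-[4-(benzyloxy)phenyl]prop-2-yn-1-ol
Conditions: 6 (2 equiv), Et2Zn (2 equiv), toluene, reflux; then (R)-BINOL (20 mol %), Ti(OiPr)4 (50 mol %), CH2Cl2, rt; then 4, rt
Reagents that add atoms: none
Why: BINOL–titanium-catalysed enantioselective addition of an alkynylzinc to an aromatic aldehyde; the (R)-ligand is expected to deliver the alkynyl group to the Re face, which gives the (R)-carbinol here because the ortho-oxygenated aryl group outranks the alkynyl group (configuration to be confirmed by Mosher ester analysis).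

Step 6
Reactants: 7 (R)-1-[3,4-bis(benzyloxy)-5-bromo-2-(triisopropylsilyloxy)phenyl]-3-[4-(benzyloxy)phenyl]prop-2-yn-1-ol
Product: 8 (R,Z)-1-[3,4-bis(benzyloxy)-5-bromo-2-(triisopropylsilyloxy)phenyl]-3-[4-(benzyloxy)phenyl]prop-2-en-1-ol
Conditions: H2 (1 atm), Lindlar catalyst, quinoline, EtOAc, rt
Reagents that add atoms: none
Why: Lindlar semihydrogenation delivers H2 syn on the poisoned palladium surface to give the (Z)-alkene, leaving the carbinol centre, aryl bromide, benzyl ethers and silyl ether untouched.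

Step 7
Reactants: 8 (R,Z)-1-[3,4-bis(benzyloxy)-5-bromo-2-(triisopropylsilyloxy)phenyl]-3-[4-(benzyloxy)phenyl]prop-2-en-1-ol
Product: 11 (2R,3R,4S)-7,8-bis(benzyloxy)-2-[4-(benzyloxy)phenyl]-6-bromochromane-3,4-diol, via silyl epoxide 9 (not isolated), via phenol epoxide 10 (not isolated)
Conditions: mCPBA (1.2 equiv), NaHCO3, CH2Cl2, −20 to 0 °C; aq. NaHCO3/Na2S2O3 wash, crude 9 in THF; TBAF (1.2 equiv), 0 °C to rt
Reagents that add atoms: meta-chloroperoxybenzoic acid, OOC(=O)c1cccc(Cl)c1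
Why: Hydroxyl-directed peracid epoxidation of a Z-allylic alcohol (threo, oxygen delivered syn to OH in the A1,3-minimised conformer, which sets C3) followed by fluoride-triggered 6-endo-tet opening of the cis-epoxide at benzylic C2 by the phenoxide with inversion (sets C2), so the (R)-carbinol should give the 2,3-cis-3,4-trans ring.

Step 8
Reactants: 11 (2R,3R,4S)-7,8-bis(benzyloxy)-2-[4-(benzyloxy)phenyl]-6-bromochromane-3,4-diol
Product: 12 (2R,3S)-7,8-bis(benzyloxy)-2-[4-(benzyloxy)phenyl]-6-bromo-3-hydroxychroman-4-one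
Conditions: activated MnO2 (15 equiv), CH2Cl2, rt
Reagents that add atoms: none
Why: Chemoselective MnO2 oxidation of the electron-rich benzylic C4 carbinol in the presence of the non-benzylic C3–OH under neutral conditions that should not enolise the 2,3-cis α-ketol; the C4 centre is erased so that it can be reset.

Step 9
Reactants: 12 (2R,3S)-7,8-bis(benzyloxy)-2-[4-(benzyloxy)phenyl]-6-bromo-3-hydroxychroman-4-one
Product: 13 (2R,3R,4R)-7,8-bis(benzyloxy)-2-[4-(benzyloxy)phenyl]-6-bromochromane-3,4-diol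
Conditions: NaBH4, THF/MeOH, −40 to 0 °C
Reagents that add atoms: none
Why: Borohydride reduction of the aryl ketone; in the half-chair with equatorial 2-aryl and axial 3-OH, hydride should add anti to the axial C3–O bond (Felkin–Anh, axial attack), which places the new 4-OH cis to the 3-OH and gives the all-cis diol.

Step 10
Reactants: 7 (R)-1-[3,4-bis(benzyloxy)-5-bromo-2-(triisopropylsilyloxy)phenyl]-3-[4-(benzyloxy)phenyl]prop-2-yn-1-ol
Product: 14 (R)-1-[3,4-bis(benzyloxy)-5-(4,4,5,5-tetramethyl-1,3,2-dioxaborolan-2-yl)-2-(triisopropylsilyloxy)phenyl]-3-[4-(benzyloxy)phenyl]prop-2-yn-1-ol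
Conditions: B2pin2 (1.3 equiv), Pd(dppf)Cl2 (5 mol %), KOAc, 1,4-dioxane, 85 °C
Reagents that add atoms: bis(pinacolato)diboron, CC1(C)OB(OC1(C)C)B1OC(C)(C)C(C)(C)O1
Why: Miyaura borylation of the aryl bromide; the weak acetate base should leave the free propargylic alcohol, the internal alkyne and the aryl silyl ether alone.

Step 11
Reactants: 13 (2R,3R,4R)-7,8-bis(benzyloxy)-2-[4-(benzyloxy)phenyl]-6-bromochromane-3,4-diol; 14 (R)-1-[3,4-bis(benzyloxy)-5-(4,4,5,5-tetramethyl-1,3,2-dioxaborolan-2-yl)-2-(triisopropylsilyloxy)phenyl]-3-[4-(benzyloxy)phenyl]prop-2-yn-1-ol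
Product: 15 (2R,3R,4R)-7,8-bis(benzyloxy)-2-[4-(benzyloxy)phenyl]-6-{2,3-bis(benzyloxy)-5-[(R)-3-(4-(benzyloxy)phenyl)-1-hydroxyprop-2-yn-1-yl]-4-(triisopropylsilyloxy)phenyl}chromane-3,4-diol
Conditions: SPhos Pd G3 (5 mol %), K3PO4 (aq. 0.5 M), THF, 40 °C
Reagents that add atoms: none
Why: Suzuki–Miyaura coupling; each partner has a single ortho-benzyloxy group, so the biaryl is only di-ortho-substituted (freely rotating, no atropisomers) and within reach of a dialkylbiarylphosphine catalyst, while the mild biphasic base at 40 °C should spare the free hydroxyls and the aryl silyl ether.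

Step 12
Reactants: 15 (2R,3R,4R)-7,8-bis(benzyloxy)-2-[4-(benzyloxy)phenyl]-6-{2,3-bis(benzyloxy)-5-[(R)-3-(4-(benzyloxy)phenyl)-1-hydroxyprop-2-yn-1-yl]-4-(triisopropylsilyloxy)phenyl}chromane-3,4-diol
Product: 16 (2R,3R,4R)-7,8-bis(benzyloxy)-2-[4-(benzyloxy)phenyl]-6-{2,3-bis(benzyloxy)-5-[(R,Z)-3-(4-(benzyloxy)phenyl)-1-hydroxyprop-2-en-1-yl]-4-(triisopropylsilyloxy)phenyl}chromane-3,4-diol
Conditions: H2 (1 atm), Lindlar catalyst, quinoline, EtOAc, rt
Reagents that add atoms: none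
Why: Lindlar semihydrogenation (syn addition of H2) should give the (Z)-alkene needed for the cis-epoxide without reducing benzyl ethers or the benzylic C–O bonds of the finished ring.

Step 13
Reactants: 16 (2R,3R,4R)-7,8-bis(benzyloxy)-2-[4-(benzyloxy)phenyl]-6-{2,3-bis(benzyloxy)-5-[(R,Z)-3-(4-(benzyloxy)phenyl)-1-hydroxyprop-2-en-1-yl]-4-(triisopropylsilyloxy)phenyl}chromane-3,4-diol
Product: 19 (2R,2'R,3R,3'R,4R,4'S)-7,7',8,8'-tetrakis(benzyloxy)-2,2'-bis[4-(benzyloxy)phenyl]-[6,6'-bichromane]-3,3',4,4'-tetrol, via silyl epoxide 17 (not isolated), via phenol epoxide 18 (not isolated)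
Conditions: mCPBA (1.2 equiv), NaHCO3, CH2Cl2, −20 to 0 °C; aq. NaHCO3/Na2S2O3 wash, crude 17 in THF; TBAF (1.2 equiv), 0 °C to rt
Reagents that add atoms: meta-chloroperoxybenzoic acid, OOC(=O)c1cccc(Cl)c1
Why: Mechanism: the peracid, hydrogen-bonded to the free C4'–OH, transfers oxygen to the electron-rich (Z)-C2'=C3' bond from the face that the hydroxyl occupies in the A1,3-strain-minimised conformer (C4'–H eclipsing the alkene, the silyloxy-aryl group shielding the other face), giving the threo cis-epoxide 17; fluoride then unmasks the C8a' phenoxide 18, which opens the epoxide at C2' in an intramolecular SN2 reaction. The closest known reaction types are the hydroxyl-directed (Henbest-type) peracid epoxidation of Z-allylic alcohols and the phenoxide opening of aryl epoxides that closes flavan-3-ols. The pyran ring is closed 6-endo-tet through the O1'–C2' bond. C3' is controlled by the C4' carbinol through the directed, A1,3-governed face selectivity and is retained, and C2' is controlled by the cis-epoxide geometry together with inversion, so syn-epoxidation plus anti-opening should turn the (R)-carbinol into the 2'R,3'R,4'S (2,3-cis-3,4-trans) triad while C4' itself is untouched. The step needs threo over erythro epoxidation, 6-endo over 5-exo opening, inversion instead of benzylic ionisation, and reaction at one alkene in a molecule with six benzyl ethers and a free diol: the Z geometry enforces the reactive conformer, the 4-benzyloxyphenyl group makes C2' the benzylic, more electrophilic terminus while the C4' oxygen retards attack at C3', the buffered and then basic (never acidic) medium keeps the p-alkoxybenzylic epoxide off an SN1 path, and the styrenyl double bond is the only site a peracid attacks at 0 °C.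

Step 14
Reactants: 19 (2R,2'R,3R,3'R,4R,4'S)-7,7',8,8'-tetrakis(benzyloxy)-2,2'-bis[4-(benzyloxy)phenyl]-[6,6'-bichromane]-3,3',4,4'-tetrol
Product: 20 (2R,2'R,3R,3'R,4R,4'S)-2,2'-bis(4-hydroxyphenyl)-[6,6'-bichromane]-3,3',4,4',7,7',8,8'-octol
Conditions: H2 (1 atm), Pd(OH)2/C, THF/MeOH, rt
Reagents that add atoms: none
Why: Hydrogenolysis of the six aryl benzyl ethers in a neutral medium; aryl benzyl ethers should cleave much faster than the ring benzylic C2–O and C4–OH bonds, and the absence of acid avoids ionisation and epimerisation at C4 and C4'.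

**Compound list**
1 | 2,3,4-trihydroxybenzaldehyde | O=Cc1ccc(O)c(O)c1O | starting material
2 | 3,4-bis(benzyloxy)-2-hydroxybenzaldehyde | O=Cc1ccc(OCc2ccccc2)c(OCc2ccccc2)c1O | intermediate
3 | 3,4-bis(benzyloxy)-5-bromo-2-hydroxybenzaldehyde | O=Cc1cc(Br)c(OCc2ccccc2)c(OCc2ccccc2)c1O | intermediate
4 | 3,4-bis(benzyloxy)-5-bromo-2-(triisopropylsilyloxy)benzaldehyde | O=Cc1cc(Br)c(OCc2ccccc2)c(OCc2ccccc2)c1O[Si](C(C)C)(C(C)C)C(C)C | intermediate
5 | 4-(benzyloxy)benzaldehyde | O=Cc1ccc(OCc2ccccc2)cc1 | starting material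
6 | 1-(benzyloxy)-4-ethynylbenzene | C#Cc1ccc(OCc2ccccc2)cc1 | intermediate
7 | (R)-1-[3,4-bis(benzyloxy)-5-bromo-2-(triisopropylsilyloxy)phenyl]-3-[4-(benzyloxy)phenyl]prop-2-yn-1-ol | O[C@H](C#Cc1ccc(OCc2ccccc2)cc1)c1cc(Br)c(OCc2ccccc2)c(OCc2ccccc2)c1O[Si](C(C)C)(C(C)C)C(C)C | intermediate
8 | (R,Z)-1-[3,4-bis(benzyloxy)-5-bromo-2-(triisopropylsilyloxy)phenyl]-3-[4-(benzyloxy)phenyl]prop-2-en-1-ol | O[C@H](/C=C\c1ccc(OCc2ccccc2)cc1)c1cc(Br)c(OCc2ccccc2)c(OCc2ccccc2)c1O[Si](C(C)C)(C(C)C)C(C)C | intermediate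
9 | (S)-[3,4-bis(benzyloxy)-5-bromo-2-(triisopropylsilyloxy)phenyl][(2R,3S)-3-(4-(benzyloxy)phenyl)oxiran-2-yl]methanol (threo, cis-epoxide) | O[C@H]([C@H]3O[C@H]3c1ccc(OCc2ccccc2)cc1)c1cc(Br)c(OCc2ccccc2)c(OCc2ccccc2)c1O[Si](C(C)C)(C(C)C)C(C)C | intermediate
10 | (S)-[3,4-bis(benzyloxy)-5-bromo-2-hydroxyphenyl][(2R,3S)-3-(4-(benzyloxy)phenyl)oxiran-2-yl]methanol (formed as its phenoxide) | O[C@H]([C@H]3O[C@H]3c1ccc(OCc2ccccc2)cc1)c1cc(Br)c(OCc2ccccc2)c(OCc2ccccc2)c1O | intermediate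
11 | (2R,3R,4S)-7,8-bis(benzyloxy)-2-[4-(benzyloxy)phenyl]-6-bromochromane-3,4-diol (2,3-cis-3,4-trans) | Brc1cc2c(c(OCc3ccccc3)c1OCc1ccccc1)O[C@H](c1ccc(OCc3ccccc3)cc1)[C@H](O)[C@H]2O | intermediate
12 | (2R,3S)-7,8-bis(benzyloxy)-2-[4-(benzyloxy)phenyl]-6-bromo-3-hydroxychroman-4-one (2,3-cis) | Brc1cc2c(c(OCc3ccccc3)c1OCc1ccccc1)O[C@H](c1ccc(OCc3ccccc3)cc1)[C@H](O)C2=O | intermediate
13 | (2R,3R,4R)-7,8-bis(benzyloxy)-2-[4-(benzyloxy)phenyl]-6-bromochromane-3,4-diol (all-cis) | Brc1cc2c(c(OCc3ccccc3)c1OCc1ccccc1)O[C@H](c1ccc(OCc3ccccc3)cc1)[C@H](O)[C@@H]2O | intermediate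
14 | (R)-1-[3,4-bis(benzyloxy)-5-(4,4,5,5-tetramethyl-1,3,2-dioxaborolan-2-yl)-2-(triisopropylsilyloxy)phenyl]-3-[4-(benzyloxy)phenyl]prop-2-yn-1-ol | O[C@H](C#Cc1ccc(OCc2ccccc2)cc1)c1cc(B2OC(C)(C)C(C)(C)O2)c(OCc2ccccc2)c(OCc2ccccc2)c1O[Si](C(C)C)(C(C)C)C(C)C | intermediate
15 | (2R,3R,4R)-7,8-bis(benzyloxy)-2-[4-(benzyloxy)phenyl]-6-{2,3-bis(benzyloxy)-5-[(R)-3-(4-(benzyloxy)phenyl)-1-hydroxyprop-2-yn-1-yl]-4-(triisopropylsilyloxy)phenyl}chromane-3,4-diol | O[C@H](C#Cc1ccc(OCc2ccccc2)cc1)c1cc(-c2cc3c(c(OCc4ccccc4)c2OCc2ccccc2)O[C@H](c2ccc(OCc4ccccc4)cc2)[C@H](O)[C@@H]3O)c(OCc2ccccc2)c(OCc2ccccc2)c1O[Si](C(C)C)(C(C)C)C(C)C | intermediate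
16 | (2R,3R,4R)-7,8-bis(benzyloxy)-2-[4-(benzyloxy)phenyl]-6-{2,3-bis(benzyloxy)-5-[(R,Z)-3-(4-(benzyloxy)phenyl)-1-hydroxyprop-2-en-1-yl]-4-(triisopropylsilyloxy)phenyl}chromane-3,4-diol | O[C@H](/C=C\c1ccc(OCc2ccccc2)cc1)c1cc(-c2cc3c(c(OCc4ccccc4)c2OCc2ccccc2)O[C@H](c2ccc(OCc4ccccc4)cc2)[C@H](O)[C@@H]3O)c(OCc2ccccc2)c(OCc2ccccc2)c1O[Si](C(C)C)(C(C)C)C(C)C | intermediate
17 | (2R,3R,4R)-7,8-bis(benzyloxy)-2-[4-(benzyloxy)phenyl]-6-{2,3-bis(benzyloxy)-5-[(S)-hydroxy((2R,3S)-3-(4-(benzyloxy)phenyl)oxiran-2-yl)methyl]-4-(triisopropylsilyloxy)phenyl}chromane-3,4-diol | O[C@H]([C@H]5O[C@H]5c1ccc(OCc2ccccc2)cc1)c1cc(-c2cc3c(c(OCc4ccccc4)c2OCc2ccccc2)O[C@H](c2ccc(OCc4ccccc4)cc2)[C@H](O)[C@@H]3O)c(OCc2ccccc2)c(OCc2ccccc2)c1O[Si](C(C)C)(C(C)C)C(C)C | intermediate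
18 | (2R,3R,4R)-7,8-bis(benzyloxy)-2-[4-(benzyloxy)phenyl]-6-{2,3-bis(benzyloxy)-4-hydroxy-5-[(S)-hydroxy((2R,3S)-3-(4-(benzyloxy)phenyl)oxiran-2-yl)methyl]phenyl}chromane-3,4-diol (formed as its phenoxide) | O[C@H]([C@H]5O[C@H]5c1ccc(OCc2ccccc2)cc1)c1cc(-c2cc3c(c(OCc4ccccc4)c2OCc2ccccc2)O[C@H](c2ccc(OCc4ccccc4)cc2)[C@H](O)[C@@H]3O)c(OCc2ccccc2)c(OCc2ccccc2)c1O | intermediate
19 | (2R,2'R,3R,3'R,4R,4'S)-7,7',8,8'-tetrakis(benzyloxy)-2,2'-bis[4-(benzyloxy)phenyl]-[6,6'-bichromane]-3,3',4,4'-tetrol | O(Cc6ccccc6)c1ccc([C@H]2Oc3c(cc(-c4cc5c(c(OCc6ccccc6)c4OCc6ccccc6)O[C@H](c4ccc(OCc6ccccc6)cc4)[C@H](O)[C@H]5O)c(OCc6ccccc6)c3OCc6ccccc6)[C@@H](O)[C@H]2O)cc1 | intermediate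
20 | (2R,2'R,3R,3'R,4R,4'S)-2,2'-bis(4-hydroxyphenyl)-[6,6'-bichromane]-3,3',4,4',7,7',8,8'-octol (CNP0121763.1) | Oc1ccc([C@H]2Oc3c(cc(-c4cc5c(c(O)c4O)O[C@H](c4ccc(O)cc4)[C@H](O)[C@H]5O)c(O)c3O)[C@@H](O)[C@H]2O)cc1 | target

**Totals and risks**

Total step count: 14. Longest linear sequence: 12 steps (1, 2, 3, 5, 6, 7, 8, 9, 11, 12, 13, 14).

Steps most likely to fail:

1. Step 13. What may go wrong: erosion of face selectivity in the directed epoxidation, opening at C3' (5-exo) or ionisation of the electron-rich epoxide when the cascade has to run on the crowded hexabenzylated biaryl. The fallback changes the order of events, so that the ring is closed before the biaryl bond is made. It sets out from 11, whose pyran ring already carries the 2R,3R,4S triad. Miyaura borylation (B2pin2, Pd(dppf)Cl2, KOAc, dioxane, 85 °C) should give the pinacol boronate F1, and Suzuki–Miyaura coupling of F1 with bromide 13 under the conditions of step 11 would rejoin the route at 19.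

2. Step 8 (with step 9). What may go wrong: over-oxidation towards the flavonol, or epimerisation of the 2,3-cis α-ketol at C2/C3 before or during the reduction. The fallback resets C4 before ring closure and sets out from 8. The threo epoxide 9 is isolated after the buffered epoxidation and oxidised with Dess–Martin periodinane to the cis-epoxy ketone F2. Chelation-controlled reduction with Zn(BH4)2 (Et2O, −20 °C) should give the erythro epoxy alcohol F3. TBAF then frees the phenol epoxide F4 (not isolated), which closes 6-endo with inversion at C2 to the all-cis diol, rejoining the route at 13.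

3. Step 5. What may go wrong: poor enantioface discrimination by the BINOL–titanium catalyst at the aldehyde flanked by the bulky silyloxy group. The fallback sets the centre by reduction instead of C–C bond formation and sets out from 4 and 6. Addition of the lithium acetylide of 6 (n-BuLi, THF, −78 °C) gives the racemic propargylic alcohol F5, and Dess–Martin oxidation gives the ynone F6. Corey–Bakshi–Shibata reduction ((S)-Me-CBS, catecholborane, toluene, −78 °C, aryl as the large group) should then rejoin the route at 7.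

**Further compounds**
F1 | step 13 | (2R,3R,4S)-7,8-bis(benzyloxy)-2-[4-(benzyloxy)phenyl]-6-(4,4,5,5-tetramethyl-1,3,2-dioxaborolan-2-yl)chromane-3,4-diol | CC1(C)OB(OC1(C)C)c1cc2c(c(OCc3ccccc3)c1OCc1ccccc1)O[C@H](c1ccc(OCc3ccccc3)cc1)[C@H](O)[C@H]2O
F2 | step 8 | [3,4-bis(benzyloxy)-5-bromo-2-(triisopropylsilyloxy)phenyl][(2S,3S)-3-(4-(benzyloxy)phenyl)oxiran-2-yl]methanone (cis-epoxy ketone) | O=C([C@H]3O[C@H]3c1ccc(OCc2ccccc2)cc1)c1cc(Br)c(OCc2ccccc2)c(OCc2ccccc2)c1O[Si](C(C)C)(C(C)C)C(C)C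
F3 | step 8 | (R)-[3,4-bis(benzyloxy)-5-bromo-2-(triisopropylsilyloxy)phenyl][(2R,3S)-3-(4-(benzyloxy)phenyl)oxiran-2-yl]methanol (erythro) | O[C@@H]([C@H]3O[C@H]3c1ccc(OCc2ccccc2)cc1)c1cc(Br)c(OCc2ccccc2)c(OCc2ccccc2)c1O[Si](C(C)C)(C(C)C)C(C)C
F4 | step 8 | (R)-[3,4-bis(benzyloxy)-5-bromo-2-hydroxyphenyl][(2R,3S)-3-(4-(benzyloxy)phenyl)oxiran-2-yl]methanol (erythro, formed as its phenoxide) | O[C@@H]([C@H]3O[C@H]3c1ccc(OCc2ccccc2)cc1)c1cc(Br)c(OCc2ccccc2)c(OCc2ccccc2)c1O
F5 | step 5 | rac-1-[3,4-bis(benzyloxy)-5-bromo-2-(triisopropylsilyloxy)phenyl]-3-[4-(benzyloxy)phenyl]prop-2-yn-1-ol | OC(C#Cc1ccc(OCc2ccccc2)cc1)c1cc(Br)c(OCc2ccccc2)c(OCc2ccccc2)c1O[Si](C(C)C)(C(C)C)C(C)C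
F6 | step 5 | 1-[3,4-bis(benzyloxy)-5-bromo-2-(triisopropylsilyloxy)phenyl]-3-[4-(benzyloxy)phenyl]prop-2-yn-1-one | O=C(C#Cc1ccc(OCc2ccccc2)cc1)c1cc(Br)c(OCc2ccccc2)c(OCc2ccccc2)c1O[Si](C(C)C)(C(C)C)C(C)C
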